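**Strategy.** The route rests on cutting the C5–C6 bond of the tetradecyl chain (C1 = AcOCH2, C14 on ring C3). This is an unactivated CH2–CH2 link in the unbranched C1–C14 tether between the acetate oxygen and the furan-2,5-dione ring. With no polar handle nearby, the bond is made at the alkene level by Ru-carbene cross-metathesis ([2+2]/retro-[2+2] through a ruthenacyclobutane, ethene extruded) of hex-5-enyl acetate with 3-(dec-9-enyl)-4-methylfuran-2,5-dione. The new C5=C6 alkene is saturated in the same flask by the Ru hydride formed under H2. The tetrasubstituted, electron-poor ring C3=C4 alkene should be inert to both events. The anhydride partner comes in one step from a Barton decarboxylative addition to citraconic anhydride.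

Key step: step 2

Remark: the target has no stereocentre and no stereogenic double bond (its only C=C lies in the five-membered ring), so it is achiral and no stereocontrol is required.

Step 1
Reactants: 1 undec-10-enoyl chloride; 2 sodium pyrithione (sodium 2-thioxopyridin-1(2H)-olate); 3 citraconic anhydride (3-methylfuran-2,5-dione)
Product: 6 3-(dec-9-en-1-yl)-4-methylfuran-2,5-dione, via Barton ester 4 (not isolated), via pyridylthio adduct 5 (not isolated)
Conditions: 2 (1.1 equiv), DMAP (cat.), CH2Cl2, rt, dark; then 3 (5 equiv), hν (W lamp), 15 °C; then Et3N (0.2 equiv), rt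
Reagents that add atoms: none
Why: Acyl transfer gives the Barton ester, whose visible-light homolysis and decarboxylation release the nucleophilic dec-9-enyl radical that adds to the unsubstituted CH carbon of electron-poor citraconic anhydride, the tertiary α-acyl radical carrying the chain by 2-pyridylthio transfer (Barton decarboxylative radical addition), and base-catalysed E1cB loss of pyridine-2-thiol then restores the ring C3=C4 double bond, which erases both transient stereocentres of 5.

Step 2
Reactants: 6 3-(dec-9-en-1-yl)-4-methylfuran-2,5-dione; 7 hex-5-en-1-yl acetate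
Product: 9 Aspergillus acid E, via alkenyl acetate 8 (not isolated)
Conditions: 7 (4 equiv), Grubbs II (5 mol %), ClCH2CH2Cl, 45 °C, Ar sweep; then H2 (7 bar), 70 °C
Reagents that add atoms: none
Why: The Ru benzylidene exchanges with one terminal alkene to a Ru alkylidene, which undergoes [2+2] cycloaddition with the other terminal alkene to a ruthenacyclobutane; cycloreversion joins C5 to C6 as a double bond and extrudes ethene, whose removal drives the equilibrium. Under H2 the same Ru residue is converted into a Ru hydride that saturates C5=C6, so the step is a tandem olefin cross-metathesis–hydrogenation, a known one-pot reaction type. No ring of the target is closed (the only ring formed is the transient four-membered ruthenacycle) and no stereocentre is created, and the E/Z geometry of 8 is irrelevant because it is erased by the hydrogenation. The step needs cross- over self-metathesis, which for two unhindered terminal alkenes is secured by the excess of the cheap partner 7, whose homodimer re-enters the cycle by secondary metathesis. It also needs chemoselectivity for the chain alkene, which the substrate secures because the ring C3=C4 alkene is tetrasubstituted and flanked by two acyl groups and should therefore be too hindered and electron-poor for carbene [2+2] or hydride insertion. The acetate and the anhydride are inert to both Ru species, and the hydrogenated homodimers differ enough in size and polarity from 9 to be removed by chromatography.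

**Compound list**
1 | undec-10-enoyl chloride | C=CCCCCCCCCC(=O)Cl | starting material
2 | sodium pyrithione (sodium 2-thioxopyridin-1(2H)-olate) | [Na+].[O-]N1C=CC=CC1=S | starting material
3 | citraconic anhydride (3-methylfuran-2,5-dione) | CC1=CC(=O)OC1=O | starting material
4 | 2-thioxopyridin-1(2H)-yl undec-10-enoate (Barton ester) | C=CCCCCCCCCC(=O)ON1C=CC=CC1=S | intermediate
5 | 3-(dec-9-en-1-yl)-4-methyl-4-(pyridin-2-ylsulfanyl)oxolane-2,5-dione (racemic mixture of diastereomers) | C=CCCCCCCCCC1C(=O)OC(=O)C1(C)Sc2ccccn2 | intermediate
6 | 3-(dec-9-en-1-yl)-4-methylfuran-2,5-dione | C=CCCCCCCCCC1=C(C)C(=O)OC1=O | intermediate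
7 | hex-5-en-1-yl acetate | CC(=O)OCCCCC=C | starting material
8 | 14-(4-methyl-2,5-dioxo-2,5-dihydrofuran-3-yl)tetradec-5-en-1-yl acetate (E/Z mixture) | CC(=O)OCCCCC=CCCCCCCCCC1=C(C)C(=O)OC1=O | intermediate
9 | Aspergillus acid E, 14-(4-methyl-2,5-dioxo-2,5-dihydrofuran-3-yl)tetradecyl acetate | CC(=O)OCCCCCCCCCCCCCCC1=C(C)C(=O)OC1=O | target

**Total step count:** 2. **Longest linear sequence:** 2 steps.

**Steps most likely to fail.** The route has only two steps, so the third entry is the elimination stage that closes step 1.

1. Step 2 (key step). Self-metathesis may compete with cross-metathesis. More seriously, Ru-hydride-induced migration of the terminal double bonds before metathesis would change the chain length by CH2 units and give homologues that cannot be separated. The in-flask hydrogenation may also stall. The fallback sets out from 6 and comes back at 9, passing through 8. The terminal alkene of 6 is ozonised (O3, CH2Cl2, −78 °C; the electron-poor ring alkene should react far more slowly) to the secondary ozonide 3-methyl-4-[8-(1,2,4-trioxolan-3-yl)octyl]furan-2,5-dione F1. Dimethyl sulfide reduces this to 9-(4-methyl-2,5-dioxo-2,5-dihydrofuran-3-yl)nonanal F2. Commercial 5-bromopentyl acetate and PPh3 (MeCN, reflux) give (5-acetoxypentyl)triphenylphosphonium bromide F3. NaHMDS (THF, −78 °C) converts it into (5-acetoxypentylidene)triphenylphosphorane F4, which is added to F2 at −78 °C, where the aldehyde should be attacked much faster than the hindered anhydride carbonyls. This Wittig reaction forms the same C5=C6 bond at a fixed position and gives 8, isolated here. Hydrogenation of 8 with H2 and RhCl(PPh3)3 in toluene, a catalyst that does not reduce tetrasubstituted alkenes, should give 9.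

2. Step 1, radical stage. The dec-9-enyl radical may be captured by the thiocarbonyl group of a second Barton ester molecule (decarboxylative rearrangement to the alkyl pyridyl sulfide) faster than it adds to the trisubstituted alkene of citraconic anhydride. The fallback sets out from 3 and comes back at 6; it replaces the radical addition by a polar Wittig sequence. Condensation of 3 with p-toluidine (AcOH, reflux) gives 3-methyl-1-(4-methylphenyl)-1H-pyrrole-2,5-dione F5. Heating F5 with PPh3 and commercial dec-9-enal in AcOH (phosphine conjugate addition, ylide formation and Wittig reaction in one operation) gives (E)-3-(dec-9-en-1-ylidene)-4-methyl-1-(4-methylphenyl)pyrrolidine-2,5-dione F6. Et3N in refluxing THF moves the exocyclic double bond into the ring to give 3-(dec-9-en-1-yl)-4-methyl-1-(4-methylphenyl)-1H-pyrrole-2,5-dione F7. KOH in THF/MeOH/water at reflux opens and cleaves the imide to dipotassium (2Z)-2-(dec-9-en-1-yl)-3-methylbut-2-enedioate F8, and acidification with HCl closes the anhydride to 6.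

3. Step 1, elimination stage. The base-mediated loss of pyridine-2-thiol from 5 may be incomplete or reversible through thiol re-addition. The fallback sets out from 5 and comes back at 6; it replaces the E1cB step by an irreversible sulfoxide syn-elimination. Crude 5 is oxidised with mCPBA (1.0 equiv, CH2Cl2, −40 °C), where the sulfide should react far faster than the terminal alkene, to 3-(dec-9-en-1-yl)-4-methyl-4-(pyridin-2-ylsulfinyl)oxolane-2,5-dione F9. Warming F9 in toluene (60 °C) should expel pyridine-2-sulfenic acid and give 6.

**Further compounds**
F1 | step 2 | 3-methyl-4-[8-(1,2,4-trioxolan-3-yl)octyl]furan-2,5-dione | CC1=C(CCCCCCCCC2OCOO2)C(=O)OC1=O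
F2 | step 2 | 9-(4-methyl-2,5-dioxo-2,5-dihydrofuran-3-yl)nonanal | O=CCCCCCCCCC1=C(C)C(=O)OC1=O
F3 | step 2 | (5-acetoxypentyl)triphenylphosphonium bromide | CC(=O)OCCCCC[P+](c1ccccc1)(c1ccccc1)c1ccccc1.[Br-]
F4 | step 2 | (5-acetoxypentylidene)triphenylphosphorane | CC(=O)OCCCCC=P(c1ccccc1)(c1ccccc1)c1ccccc1
F5 | step 1 | 3-methyl-1-(4-methylphenyl)-1H-pyrrole-2,5-dione | CC1=CC(=O)N(c2ccc(C)cc2)C1=O
F6 | step 1 | (E)-3-(dec-9-en-1-ylidene)-4-methyl-1-(4-methylphenyl)pyrrolidine-2,5-dione (racemic) | C=CCCCCCCC/C=C1\C(C)C(=O)N(c2ccc(C)cc2)C1=O
F7 | step 1 | 3-(dec-9-en-1-yl)-4-methyl-1-(4-methylphenyl)-1H-pyrrole-2,5-dione | C=CCCCCCCCCC1=C(C)C(=O)N(c2ccc(C)cc2)C1=O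
F8 | step 1 | dipotassium (2Z)-2-(dec-9-en-1-yl)-3-methylbut-2-enedioate | C=CCCCCCCCC/C(C(=O)[O-])=C(\C)C(=O)[O-].[K+].[K+]
F9 | step 1 | 3-(dec-9-en-1-yl)-4-methyl-4-(pyridin-2-ylsulfinyl)oxolane-2,5-dione (mixture of diastereomers) | C=CCCCCCCCCC1C(=O)OC(=O)C1(C)S(=O)c2ccccn2
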